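**Retrosynthetic overview**
1. Target 27 ⇐ thiolate O-demethylation of bis-ketal 26 ⇐ acid-mediated MOM removal and double ketalisation of bis-lactol 24 (both dihydropyran rings close last) ⇐ MeLi addition to bis-lactone 23.
2. 23 ⇐ bis(chloromethyl) arene 20 + two equivalents of the lithium enolate of (R)-lactone 21: two benzylic CH2–Cα bonds, no ring closed; both tetrahydrofuran rings are bought with the lactone.
3. 20 ⇐ dibromide 15 (double Br/Li exchange, formylation, reduction, chlorination) ⇐ aldehyde 12 + aryl Grignard from 9, then ionic deoxygenation; the aldehyde carbon of 10 fixes which oxygen carries the methyl group.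
4. 9 (dihydrobenzofuran ring, formed first) ⇐ asymmetric intramolecular Tsuji–Trost O-allylation of phenol carbonate 8 ⇐ 4-bromophenol by Claisen rearrangement and cross-metathesis.
5. Feature: in each 2,3,3a,9a-tetrahydro-4H-furo[2,3-b]chromene unit the ring-fusion carbon C3a, which carries the benzylic C4 methylene, is trans to the C3 methyl on the tetrahydrofuran ring; this is a trans-α-benzyl-β-methyl-γ-butyrolactone whose carbonyl carbon becomes the ketal carbon C9a.

Key step: step 15

Remark: carbinol 14 and lactols 24/25 form as epimer mixtures at centres that are later removed or re-set under thermodynamic control. The sense of induction of the (S,S) ligand in step 8 is assigned by analogy with closely related phenol cyclisations and is to be checked by chiral HPLC (the mirror-image ligand serves if it proves opposite).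

**Route**

Step 1
Reactants: 1 4-bromophenol
Product: 2 1-(allyloxy)-4-bromobenzene
Conditions: allyl bromide, K2CO3, acetone, reflux
Reagents that add atoms: allyl bromide, C=CCBr
Why: Williamson ether synthesis, the phenoxide displacing an unhindered allylic bromide.

Step 2
Reactants: 2 1-(allyloxy)-4-bromobenzene
Product: 3 2-allyl-4-bromophenol
Conditions: PhNEt2, 200 °C
Reagents that add atoms: none
Why: Aromatic Claisen rearrangement ([3,3]-sigmatropic shift then tautomerisation) delivers the allyl group to the ortho position, the para position being blocked by bromine.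

Step 3
Reactants: 3 2-allyl-4-bromophenol
Product: 4 (2-allyl-4-bromophenoxy)(tert-butyl)dimethylsilane
Conditions: TBSCl, imidazole, DMF, rt
Reagents that add atoms: tert-butyldimethylsilyl chloride, CC(C)(C)[Si](C)(C)Cl
Why: Imidazole-mediated silylation masks the phenol so that the side-chain alcohol can later be acylated selectively.

Step 4
Reactants: 4 (2-allyl-4-bromophenoxy)(tert-butyl)dimethylsilane
Product: 5 (E)-4-[5-bromo-2-(tert-butyldimethylsilyloxy)phenyl]-2-methylbut-2-enal
Conditions: methacrolein (5 equiv), second-generation Hoveyda–Grubbs catalyst RuCl2(H2IMes)(=CH-C6H4-2-O-i-Pr) (5 mol %), CH2Cl2, 40 °C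
Reagents that add atoms: methacrolein, C=C(C)C=O
Why: Olefin cross-metathesis of a terminal allyl arene with methacrolein is driven by loss of ethene and should give the trisubstituted enal with the thermodynamically preferred E geometry.

Step 5
Reactants: 5 (E)-4-[5-bromo-2-(tert-butyldimethylsilyloxy)phenyl]-2-methylbut-2-enal
Product: 6 (E)-4-[5-bromo-2-(tert-butyldimethylsilyloxy)phenyl]-2-methylbut-2-en-1-ol
Conditions: NaBH4, CeCl3·7H2O, MeOH, 0 °C
Reagents that add atoms: none
Why: Luche reduction gives clean 1,2-reduction of the enal without touching the alkene geometry or the aryl silyl ether.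

Step 6
Reactants: 6 (E)-4-[5-bromo-2-(tert-butyldimethylsilyloxy)phenyl]-2-methylbut-2-en-1-ol
Product: 7 (E)-4-[5-bromo-2-(tert-butyldimethylsilyloxy)phenyl]-2-methylbut-2-en-1-yl methyl carbonate
Conditions: ClCO2Me, pyridine, CH2Cl2, 0 °C
Reagents that add atoms: methyl chloroformate, COC(=O)Cl
Why: Acylation of the primary allylic alcohol installs the carbonate leaving group needed for ionisation by zerovalent palladium.

Step 7
Reactants: 7 (E)-4-[5-bromo-2-(tert-butyldimethylsilyloxy)phenyl]-2-methylbut-2-en-1-yl methyl carbonate
Product: 8 (E)-4-(5-bromo-2-hydroxyphenyl)-2-methylbut-2-en-1-yl methyl carbonate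
Conditions: Bu4NF, AcOH, THF, 0 °C
Reagents that add atoms: none
Why: Fluoride cleaves the aryl silyl ether rapidly, and the acetic acid buffer keeps the liberated phenol protonated so that the carbonate survives.

Step 8
Reactants: 8 (E)-4-(5-bromo-2-hydroxyphenyl)-2-methylbut-2-en-1-yl methyl carbonate
Product: 9 (S)-5-bromo-2-(prop-1-en-2-yl)-2,3-dihydrobenzofuran
Conditions: Pd2(dba)3·CHCl3 (2.5 mol %), (S,S)-DACH-phenyl Trost ligand (7.5 mol %), AcOH (1 equiv), CH2Cl2, rt
Reagents that add atoms: none
Why: Intramolecular asymmetric Tsuji–Trost O-allylation: the phenol attacks the internal terminus of the 2-methyl-π-allylpalladium complex in a 5-exo sense, the chiral ligand pocket selecting between the interconverting diastereomeric complexes and so setting C2 as S, while the electron-rich aryl bromide is inert to the zerovalent palladium–phosphine catalyst at room temperature.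

Step 9
Reactants: 10 2,4-dihydroxy-6-methoxybenzaldehyde
Product: 11 3,5-dibromo-2,4-dihydroxy-6-methoxybenzaldehyde
Conditions: NBS (2.05 equiv), MeCN, 0 °C → rt
Reagents that add atoms: N-bromosuccinimide, O=C1CCC(=O)N1Br
Why: Electrophilic aromatic bromination fills the only two free ring positions, both ortho/para to the hydroxyl groups, on a substrate with no other sensitive group.

Step 10
Reactants: 11 3,5-dibromo-2,4-dihydroxy-6-methoxybenzaldehyde
Product: 12 3,5-dibromo-2-methoxy-4,6-bis(methoxymethoxy)benzaldehyde
Conditions: MOMCl, i-Pr2NEt, CH2Cl2, 0 → 40 °C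
Reagents that add atoms: chloromethyl methyl ether, COCCl
Why: O-Alkylation of the two acidic bromophenols with the highly reactive chloromethyl ether gives base-stable acetals that later tolerate organolithiums and are removable by mild acid.

Step 11
Reactants: 9 (S)-5-bromo-2-(prop-1-en-2-yl)-2,3-dihydrobenzofuran; 12 3,5-dibromo-2-methoxy-4,6-bis(methoxymethoxy)benzaldehyde
Product: 14 (3,5-dibromo-2-methoxy-4,6-bis(methoxymethoxy)phenyl)[(S)-2-(prop-1-en-2-yl)-2,3-dihydrobenzofuran-5-yl]methanol as a carbinol epimer mixture, via aryl Grignard reagent 13 (not isolated)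
Conditions: 9, Mg, LiCl, THF, rt; then 12, THF, −40 → 0 °C; aq NH4Cl
Reagents that add atoms: none
Why: Grignard addition to the aldehyde is far faster than halogen–magnesium exchange at the hindered ring bromides, and the new carbinol centre is inconsequential because it is reduced next.

Step 12
Reactants: 14 diaryl carbinol
Product: 15 (S)-5-[3,5-dibromo-2-methoxy-4,6-bis(methoxymethoxy)benzyl]-2-(prop-1-en-2-yl)-2,3-dihydrobenzofuran
Conditions: Et3SiH (5 equiv), CF3CO2H (3 equiv), CH2Cl2, −40 → −10 °C
Reagents that add atoms: none
Why: Ionic hydrogenation: the doubly benzylic, alkoxy-stabilised carbinol ionises at low temperature and the cation is trapped by excess silane well before the MOM acetals or the isopropenyl group (deactivated by its allylic oxygen) are protonated.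

Step 13
Reactants: 15 dibromo diarylmethane
Product: 18 diol (each Br of 15 replaced by CH2OH), via dilithio arene 16 (not isolated), via dialdehyde 17 (not isolated)
Conditions: t-BuLi (4.4 equiv), THF/Et2O, −78 °C; DMF, −78 → 0 °C; then MeOH, NaBH4, 0 °C
Reagents that add atoms: N,N-dimethylformamide, CN(C)C=O
Why: Double bromine–lithium exchange at −78 °C outruns any deprotonation and gives aryllithiums each chelated by two flanking ether oxygens (no ortho leaving group, so no aryne); formylation with DMF and borohydride reduction in the same flask then deliver both hydroxymethyl groups.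

Step 14
Reactants: 18 diol
Product: 20 bis(chloromethyl) arene (each CH2OH of 18 replaced by CH2Cl), via bis-mesylate 19 (not isolated)
Conditions: MsCl, 2,4,6-collidine, LiCl, DMF, 0 °C; cold work-up, used at once
Reagents that add atoms: lithium chloride, [Li+].[Cl-]
Why: Mesylation followed by in situ chloride displacement converts the activated benzylic alcohols into chlorides under non-acidic conditions with a hindered base that cannot quaternise the product.

Step 15
Reactants: 20 bis(chloromethyl) arene; 21 (R)-4-methyldihydrofuran-2(3H)-one
Product: 23 bis(trans-lactone) (each CH2Cl of 20 replaced by CH2 bonded to C3 of a (3R,4R)-4-methyl-2-oxotetrahydrofuran-3-yl unit), via lithium enolate 22 (not isolated)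
Conditions: 21 (3.0 equiv), LiN(i-Pr)2 (2.9 equiv), THF, −78 °C; then 20, DMPU, −78 → −40 °C; AcOH quench at −40 °C
Reagents that add atoms: none
Why: LiN(i-Pr)2 converts 21 completely into its planar lithium enolate 22, which displaces chloride from each benzylic CH2Cl of 20 in an SN2 C-alkylation, forming the two benzylic CH2–Cα bonds. The closest known reaction type is the trans-selective α-benzylation of β-substituted γ-butyrolactone enolates used for dibenzylbutyrolactone lignans. No ring is closed in this step; both tetrahydrofuran rings arrive intact with the lactone. Each new α-stereocentre is set by the β-methyl group of its own lactone, the electrophile entering the enolate face anti to that methyl to give the (3R,4R) trans arrangement, so the two alkylations are independent and both halves come out homochiral. The step needs diastereoselectivity and clean mono-C-alkylation, secured by the small excess of lactone over amide base (so no free base meets 20 or the product), the excess of enolate at low temperature (which suppresses proton transfer, α-epimerisation and dialkylation) and the high SN2 reactivity of a benzylic chloride flanked by chelating ether oxygens on a ring with no free position. A minor cis epimer would be tolerable because the acid step 17 can equilibrate C3a through the enol ether toward the same, more stable arrangement.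

Step 16
Reactants: 23 bis(trans-lactone)
Product: 24 bis-lactol (each lactone C=O of 23 converted into C(OH)CH3; anomer mixture in equilibrium with the γ-hydroxy methyl ketone)
Conditions: MeLi (2.3 equiv), THF, −78 °C; AcOH quench at −78 °C
Reagents that add atoms: methyllithium, [Li]C
Why: Organolithium addition to a γ-lactone stops at the cyclic lithium hemiketal alkoxide at −78 °C, so a cold quench should give the methyl lactol without a second addition and without touching the α- and β-stereocentres.

Step 17
Reactants: 24 bis-lactol
Product: 26 O-methyl ether of the target (pentacyclic bis-ketal), via phenolic bis-lactol 25 (not isolated)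
Conditions: HCl (0.3 M in MeOH), 0 °C → rt; evaporate; then p-TsOH·H2O (10 mol %), MgSO4, CH2Cl2, rt
Reagents that add atoms: none
Why: Acid-catalysed acetal exchange removes both MOM groups, and each lactol ionises to a cyclic oxocarbenium ion that the neighbouring phenol traps (ketalisation, as in xyloketal-type furochromene formation); because the third oxygen is blocked as its methyl ether and the closures are reversible, the only bis-ketal that can accumulate is the target skeleton, and each new ketal carbon C9a takes the cis ring fusion imposed by its C3a neighbour, with the C3 methyl on the convex face.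

Step 18
Reactants: 26 O-methyl ether of the target
Product: 27 target CNP0131395.1
Conditions: NaSEt (5 equiv), DMF, 120 °C; aq NH4Cl
Reagents that add atoms: none
Why: Thiolate SN2 attack on the methyl group of the hindered, twisted aryl methyl ether liberates the phenol under basic conditions to which the ketals, the isopropenyl group and all stereocentres are inert.

**Compound list**
1 | 4-bromophenol | Oc1ccc(Br)cc1 | starting material
2 | 1-(allyloxy)-4-bromobenzene | C=CCOc1ccc(Br)cc1 | intermediate
3 | 2-allyl-4-bromophenol | C=CCc1cc(Br)ccc1O | intermediate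
4 | (2-allyl-4-bromophenoxy)(tert-butyl)dimethylsilane | C=CCc1cc(Br)ccc1O[Si](C)(C)C(C)(C)C | intermediate
5 | (E)-4-[5-bromo-2-(tert-butyldimethylsilyloxy)phenyl]-2-methylbut-2-enal | O=C/C(C)=C/Cc1cc(Br)ccc1O[Si](C)(C)C(C)(C)C | intermediate
6 | (E)-4-[5-bromo-2-(tert-butyldimethylsilyloxy)phenyl]-2-methylbut-2-en-1-ol | OC/C(C)=C/Cc1cc(Br)ccc1O[Si](C)(C)C(C)(C)C | intermediate
7 | (E)-4-[5-bromo-2-(tert-butyldimethylsilyloxy)phenyl]-2-methylbut-2-en-1-yl methyl carbonate | COC(=O)OC/C(C)=C/Cc1cc(Br)ccc1O[Si](C)(C)C(C)(C)C | intermediate
8 | (E)-4-(5-bromo-2-hydroxyphenyl)-2-methylbut-2-en-1-yl methyl carbonate | COC(=O)OC/C(C)=C/Cc1cc(Br)ccc1O | intermediate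
9 | (S)-5-bromo-2-(prop-1-en-2-yl)-2,3-dihydrobenzofuran | C=C(C)[C@@H]1Cc2cc(Br)ccc2O1 | intermediate
10 | 2,4-dihydroxy-6-methoxybenzaldehyde | COc1cc(O)cc(O)c1C=O | starting material
11 | 3,5-dibromo-2,4-dihydroxy-6-methoxybenzaldehyde | COc1c(Br)c(O)c(Br)c(O)c1C=O | intermediate
12 | 3,5-dibromo-2-methoxy-4,6-bis(methoxymethoxy)benzaldehyde | COCOc1c(Br)c(OCOC)c(Br)c(OC)c1C=O | intermediate
13 | [(S)-2-(prop-1-en-2-yl)-2,3-dihydrobenzofuran-5-yl]magnesium bromide | C=C(C)[C@@H]1Cc2cc([Mg]Br)ccc2O1 | intermediate
14 | (3,5-dibromo-2-methoxy-4,6-bis(methoxymethoxy)phenyl)[(S)-2-(prop-1-en-2-yl)-2,3-dihydrobenzofuran-5-yl]methanol (carbinol epimers) | C=C(C)[C@@H]1Cc2cc(C(O)c3c(OC)c(Br)c(OCOC)c(Br)c3OCOC)ccc2O1 | intermediate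
15 | (S)-5-[3,5-dibromo-2-methoxy-4,6-bis(methoxymethoxy)benzyl]-2-(prop-1-en-2-yl)-2,3-dihydrobenzofuran | C=C(C)[C@@H]1Cc2cc(Cc3c(OC)c(Br)c(OCOC)c(Br)c3OCOC)ccc2O1 | intermediate
16 | dilithio arene (each Br of 15 replaced by Li) | C=C(C)[C@@H]1Cc2cc(Cc3c(OC)c([Li])c(OCOC)c([Li])c3OCOC)ccc2O1 | intermediate
17 | dialdehyde (each Br of 15 replaced by CHO) | C=C(C)[C@@H]1Cc2cc(Cc3c(OC)c(C=O)c(OCOC)c(C=O)c3OCOC)ccc2O1 | intermediate
18 | diol (each Br of 15 replaced by CH2OH) | C=C(C)[C@@H]1Cc2cc(Cc3c(OC)c(CO)c(OCOC)c(CO)c3OCOC)ccc2O1 | intermediate
19 | bis-mesylate (each CH2OH of 18 as CH2OSO2CH3) | C=C(C)[C@@H]1Cc2cc(Cc3c(OC)c(COS(C)(=O)=O)c(OCOC)c(COS(C)(=O)=O)c3OCOC)ccc2O1 | intermediate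
20 | bis(chloromethyl) arene (each CH2OH of 18 replaced by CH2Cl) | C=C(C)[C@@H]1Cc2cc(Cc3c(OC)c(CCl)c(OCOC)c(CCl)c3OCOC)ccc2O1 | intermediate
21 | (R)-4-methyldihydrofuran-2(3H)-one | C[C@H]1COC(=O)C1 | starting material
22 | lithium enolate of 21 | C[C@H]1COC(O[Li])=C1 | intermediate
23 | bis(trans-lactone): two (3R,4R)-4-methyl-2-oxotetrahydrofuran-3-ylmethyl arms on the MOM-protected arene | C=C(C)[C@@H]1Cc2cc(Cc3c(OC)c(C[C@@H]4[C@@H](C)COC4=O)c(OCOC)c(C[C@@H]4[C@@H](C)COC4=O)c3OCOC)ccc2O1 | intermediate
24 | bis-lactol (2-hydroxy-2-methyltetrahydrofuran units, anomer mixture) | C=C(C)[C@@H]1Cc2cc(Cc3c(OC)c(C[C@@H]4[C@@H](C)COC4(C)O)c(OCOC)c(C[C@@H]4[C@@H](C)COC4(C)O)c3OCOC)ccc2O1 | intermediate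
25 | phenolic bis-lactol (24 with both MOM ethers cleaved; partly as its methyl ketal in methanol) | C=C(C)[C@@H]1Cc2cc(Cc3c(OC)c(C[C@@H]4[C@@H](C)COC4(C)O)c(O)c(C[C@@H]4[C@@H](C)COC4(C)O)c3O)ccc2O1 | intermediate
26 | O-methyl ether of the target: two (3R,3aR,9aR)-3,9a-dimethyl-2,3,3a,9a-tetrahydro-4H-furo[2,3-b]pyran-type ketal units fused to the central arene | C=C(C)[C@@H]1Cc2cc(Cc3c(OC)c4c(c5c3O[C@@]3(C)OC[C@H](C)[C@H]3C5)O[C@@]3(C)OC[C@H](C)[C@H]3C4)ccc2O1 | intermediate
27 | CNP0131395.1 | C=C(C)[C@@H]1Cc2cc(Cc3c(O)c4c(c5c3O[C@@]3(C)OC[C@H](C)[C@H]3C5)O[C@@]3(C)OC[C@H](C)[C@H]3C4)ccc2O1 | target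

**Step count**
Total: 18 steps. Longest linear sequence: 16 steps (steps 1–8, then 11–18); the arene branch (steps 9–10) and the purchased lactone join at steps 11 and 15.

**Steps most likely to fail**

Step 15 (key alkylation). The labile benzylic chloride may ionise or decompose before C–C bond formation; proton transfer from the mono- or bis-alkylated product to the enolate may cause α-epimerisation or dialkylation; facial selectivity may be eroded. The fallback sets out from dialdehyde 17 (isolated by working up step 13 before the borohydride stage) and lactone 21, and returns at 23. Base-mediated aldol condensation of 21 with both formyl groups (NaOMe, toluene, rt, acidic work-up to re-close the lactones) should give the bis(E-benzylidene lactone) F1, so no benzylic halide is handled. Conjugate reduction with Mg in MeOH then saturates both exocyclic alkenes without touching the isopropenyl group, and the methoxide present equilibrates each α-centre to the more stable trans arrangement next to the fixed β-methyl group, giving 23.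

Step 13 (double exchange and formylation). The second bromine–lithium exchange on an already anionic arene may be incomplete, or the first aryllithium may be quenched by proton transfer, giving mono-functionalised material. The fallback sets out from 15 and returns at 18, replacing the dianion by two monoanion cycles. t-BuLi (2 equiv, −78 °C) is expected to exchange first the bromine flanked by the two MOM ethers, and DMF then NaBH4 gives the bromo benzylic alcohol F2. Its lithium alkoxide (MeLi, 1 equiv) is then exchanged at the remaining bromine (t-BuLi, 2 equiv) and formylated to the hydroxy aldehyde F3, which NaBH4 reduces to 18.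

Step 16 (MeLi addition). The hemiketal alkoxide may open and take up a second methyl group, or the lactone may be enolised with loss of the α-configuration on quench. The fallback sets out from 23 and returns at 26, avoiding any tetrahedral alkoxide. Carbonyl methylenation of both lactones with Cp2TiMe2 (toluene, 70 °C) gives the bis(2-methylenetetrahydrofuran) enol ether F4. Under the acid conditions of step 17 this is protonated to the same oxocarbenium ions while the MOM groups are lost, and the phenols close both ketals to give 26 directly.

**Further compounds**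
F1 | step 15 | bis(E-benzylidene lactone): each arm of the arene as CH=C3 of a (4R)-4-methyl-2-oxotetrahydrofuran-3-ylidene unit | C=C(C)[C@@H]1Cc2cc(Cc3c(OC)c(/C=C4\[C@@H](C)COC4=O)c(OCOC)c(/C=C4\[C@@H](C)COC4=O)c3OCOC)ccc2O1
F2 | step 13 | bromo benzylic alcohol (15 with the Br between the two MOM ethers replaced by CH2OH) | C=C(C)[C@@H]1Cc2cc(Cc3c(OC)c(Br)c(OCOC)c(CO)c3OCOC)ccc2O1
F3 | step 13 | hydroxy aldehyde (F2 with the remaining Br replaced by CHO) | C=C(C)[C@@H]1Cc2cc(Cc3c(OC)c(C=O)c(OCOC)c(CO)c3OCOC)ccc2O1
F4 | step 16 | bis(exo-methylene enol ether) (each lactone C=O of 23 replaced by C=CH2) | C=C(C)[C@@H]1Cc2cc(Cc3c(OC)c(C[C@@H]4[C@@H](C)COC4=C)c(OCOC)c(C[C@@H]4[C@@H](C)COC4=C)c3OCOC)ccc2O1
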